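Eudesmane numbering is used throughout: decalin C1–C10 with ring fusion at C5/C10, C14 methyl on C10, C15 on C4, and the C11(C12)(C13) side chain on C7.

**Plan**

1. Retrosynthesis: cut the C15–O ester and the C11–C12 bond (carbonylation), then open ring B at C7–C8 and ring A at C5–C10 in one stroke. The open chain is cut further at C5–C6 (conjugate addition to butenone), C4–C15 (carbocupration) and C9=C10 (olefination).
2. Enabling feature: in ring B the bonds C5–C10 and C7–C8 lie opposite each other. The ring therefore splits into C8–C9–C10, a 3-methyl-enal unit (electrophilic at the quaternary C10, then at C8), and C5–C6–C7, flanked by C4 (an allylsilane whose γ-carbon is C5) and C11 (a methyl ketone whose α-carbon is C7).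
3. Forward: hept-6-yn-2-one is extended to an acyclic enal/allylsilane/methyl ketone. One amine-salt-catalysed cascade closes ring A (C5–C10, conjugate allylation) and then ring B (C7–C8, aldol condensation).
4. The acetyl group then becomes the acrylate ester, and the exocyclic C4=C15 alkene is transposed into the ring while C15 receives the coumarate.
5. Stereochemistry: C5 and C10 arise together in the chair transition state of the allylation under a chiral imidazolidinone (absolute control). C7 is set by equilibration to the equatorial acetyl group. The E-alkene comes with p-coumaric acid.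

Key step: step 5

Assumption: hept-6-yn-2-one is treated as purchasable, and the (2S) catalyst is assumed to shield the iminium face that leads to the (5R,10R) series; if the sense is opposite, the (2R) catalyst is used.

**Route**

Step 1
Reactants: 1 hept-6-yn-2-one; 2 triethyl phosphonoacetate
Product: 3 ethyl (2E)-3-methyloct-2-en-7-ynoate
Conditions: NaH, THF, 0 °C to rt
Reagents that add atoms: none
Why: Horner–Wadsworth–Emmons olefination of the methyl ketone with the stabilized phosphonate anion should give mainly the (E)-trisubstituted enoate (the minor Z isomer is removed by chromatography, although both geometries should converge in step 5 through iminium/dienamine equilibration), and the terminal alkyne is not deprotonated by this anion.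

Step 2
Reactants: 3 ethyl (2E)-3-methyloct-2-en-7-ynoate; 4 but-3-en-2-one
Product: 7 ethyl (2E,7Z)-3-methyl-11-oxo-7-[(trimethylsilyl)methyl]dodeca-2,7-dienoate, via alkenylcopper 5 (not isolated), via silyl enol ether 6 (not isolated)
Conditions: Me3SiCH2MgCl, CuBr·SMe2, Et2O/Me2S, −40 to −15 °C; then 4, Me3SiCl, −78 to −20 °C; aq NH4Cl
Reagents that add atoms: (trimethylsilyl)methylmagnesium chloride, C[Si](C)(C)C[Mg]Cl
Why: syn-carbocupration of the terminal alkyne should put CH2SiMe3 on the internal carbon and copper on the terminal carbon, so that Me3SiCl-assisted conjugate addition of the alkenylcopper to butenone fixes the trisubstituted allylsilane with C6 cis to CH2SiMe3 (7Z); the β,β-disubstituted enoate is inert to the neutral organocopper.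

Step 3
Reactants: 7 ethyl (2E,7Z)-3-methyl-11-oxo-7-[(trimethylsilyl)methyl]dodeca-2,7-dienoate
Product: 8 (2E,7Z)-3-methyl-7-[(trimethylsilyl)methyl]dodeca-2,7-diene-1,11-diol
Conditions: i-Bu2AlH, CH2Cl2, −78 to 0 °C; aq potassium sodium tartrate
Reagents that add atoms: none
Why: the aluminium hydride should reduce the conjugated ester by 1,2-addition to the allylic alcohol and the ketone to the carbinol (its new stereocentre forms unselectively and is erased in step 4) without touching the allylsilane, which avoids a protecting group.

Step 4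
Reactants: 8 (2E,7Z)-3-methyl-7-[(trimethylsilyl)methyl]dodeca-2,7-diene-1,11-diol
Product: 9 (2E,7Z)-3-methyl-11-oxo-7-[(trimethylsilyl)methyl]dodeca-2,7-dienal
Conditions: DMP (1,1,1-triacetoxy-1,1-dihydro-1,2-benziodoxol-3(1H)-one), pyridine, CH2Cl2, 0 °C to rt
Reagents that add atoms: none
Why: periodinane oxidation under pyridine buffering should convert the allylic alcohol to the enal and the secondary alcohol to the methyl ketone in one operation, under conditions too weakly acidic to protodesilylate the allylsilane.

Step 5
Reactants: 9 (2E,7Z)-3-methyl-11-oxo-7-[(trimethylsilyl)methyl]dodeca-2,7-dienal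
Product: 12 1-[(4aR,8aS)-4a-methyl-8-methylidene-1,4,4a,5,6,7,8,8a-octahydronaphthalen-2-yl]ethan-1-one, via monocyclic aldehyde 10 (not isolated), via aldol adduct 11 (not isolated)
Conditions: (2S)-2-tert-butyl-3-methylimidazolidin-4-one trifluoroacetate (20 mol %), wet CHCl3, −20 °C to rt, then 45 °C
Reagents that add atoms: none
Why: Proposed new method: the amine salt should condense with the enal to an iminium ion whose β-carbon C10 is attacked by the γ-carbon C5 of the allylsilane (Hosomi–Sakurai-type conjugate allylation; ring A closes through a six-membered chair, 6-exo-trig at the acceptor and endo with respect to the allylsilane double bond), and the β-silyl cation at C4 then loses the silyl group to leave the exocyclic C4=C15 alkene and an enamine. Protonation of that enamine re-forms an iminium ion or aldehyde at C8 (compound 10), so the same catalyst turns C8 back into an electrophile; the acid-catalysed enol of the methyl ketone adds through C7 in a 6-(enolexo)-exo-trig Mannich/aldol closure of ring B, and E1cB loss of amine or water from 11 gives the conjugated enone. The closest known reaction types are iminium-catalysed additions of π-nucleophiles and hydride to enals (including β,β-disubstituted ones), Lewis-acid-mediated intramolecular Hosomi–Sakurai additions to β,β-disubstituted enones, and amine-salt-catalysed aldol condensation of 7-oxoalkanals to 1-acetylcyclohexenes. C5 and C10 are set together: the (7Z) allylsilane geometry places the C6 chain pseudo-equatorial and the bulky catalyst-bound iminium arm should also sit pseudo-equatorial, so the C10 methyl ends axial and anti to H-5 (trans fusion after ring B closes), while the tert-butyl group of the catalyst blocks one iminium face and fixes the absolute configuration. The step needs conjugate attack at C10 rather than 1,2-attack at C8, which ring size secures (six against eight), and aldol closure C7 to C8 rather than C9 to C11, which is secured because C8 is re-formed as the better acceptor and C9 is neopentylic.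

Step 6
Reactants: 12 1-[(4aR,8aS)-4a-methyl-8-methylidene-1,4,4a,5,6,7,8,8a-octahydronaphthalen-2-yl]ethan-1-one
Product: 13 1-[(2R,4aR,8aS)-4a-methyl-8-methylidenedecahydronaphthalen-2-yl]ethan-1-one
Conditions: [CuH(PPh3)]6, PhH, H2O (2 equiv), rt; then K2CO3, MeOH, rt
Reagents that add atoms: none
Why: conjugate hydride delivery from the copper hydride should reduce only the enone (the isolated exocyclic alkene is inert), and base equilibration of the epimerizable C7 centre should place the acetyl group equatorial (7β, H-7α), as in the target.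

Step 7
Reactants: 13 1-[(2R,4aR,8aS)-4a-methyl-8-methylidenedecahydronaphthalen-2-yl]ethan-1-one
Product: 15 1-[(2R,4aR,8aS)-4a-methyl-8-methylidenedecahydronaphthalen-2-yl]ethenyl trifluoromethanesulfonate, via potassium enolate 14 (not isolated)
Conditions: KN(SiMe3)2, THF, −78 °C; PhNTf2, −78 to 0 °C
Reagents that add atoms: N-phenylbis(trifluoromethanesulfonimide), O=S(=O)(N(c1ccccc1)S(=O)(=O)C(F)(F)F)C(F)(F)F
Why: kinetic deprotonation by the hindered amide base should occur at the methyl group rather than at the tertiary C7–H, so O-sulfonylation gives the terminal enol triflate without epimerizing C7.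

Step 8
Reactants: 15 1-[(2R,4aR,8aS)-4a-methyl-8-methylidenedecahydronaphthalen-2-yl]ethenyl trifluoromethanesulfonate
Product: 16 methyl 2-[(2R,4aR,8aS)-4a-methyl-8-methylidenedecahydronaphthalen-2-yl]prop-2-enoate (methyl costate)
Conditions: Pd(OAc)2, 1,3-bis(diphenylphosphino)propane, Et3N, CO (1 atm), MeOH/DMF, 60 °C
Reagents that add atoms: carbon monoxide, [C-]#[O+]; methanol, CO
Why: palladium-catalysed methoxycarbonylation of the vinyl triflate (oxidative addition, CO insertion, methanolysis) should turn C11–OTf into the α-substituted acrylate ester and leave all stereocentres untouched.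

Step 9
Reactants: 16 methyl 2-[(2R,4aR,8aS)-4a-methyl-8-methylidenedecahydronaphthalen-2-yl]prop-2-enoate
Product: 17 methyl 3ξ-hydroxyeudesma-4(15),11(13)-dien-12-oate
Conditions: SeO2 (0.3 equiv), t-BuOOH, CH2Cl2, 0 °C to rt
Reagents that add atoms: selenium dioxide (oxygen carrier), O=[Se]=O; tert-butyl hydroperoxide (stoichiometric oxygen source), CC(C)(C)OO
Why: allylic hydroxylation by SeO2 (ene reaction at the terminal carbon C15, then [2,3]-sigmatropic shift) should attack the electron-rich exocyclic alkene rather than the acrylate and, following the usual CH2 over CH preference, remove H-3 to give the 3-hydroxy-4(15)-ene; the new C3 centre forms unselectively and is lost in step 10.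

Step 10
Reactants: 17 methyl 3ξ-hydroxyeudesma-4(15),11(13)-dien-12-oate
Product: 19 methyl 15-chloroeudesma-3,11(13)-dien-12-oate, via chlorosulfite 18 (not isolated)
Conditions: SOCl2, Et2O, 0 °C
Reagents that add atoms: thionyl chloride, O=S(Cl)Cl
Why: the chlorosulfite of the secondary allylic alcohol should collapse by the SNi′ pathway in ether, moving the double bond into the ring (C3=C4) and delivering chloride to the primary carbon C15, which is also the more stable allylic isomer.

Step 11
Reactants: 19 methyl 15-chloroeudesma-3,11(13)-dien-12-oate; 20 (E)-4-hydroxycinnamic acid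
Product: 21 methyl 15-[(E)-4-hydroxycinnamoyloxy]eudesma-3,11(13)-dien-12-oate (target)
Conditions: KHCO3, NaI (cat.), DMF, rt
Reagents that add atoms: none
Why: with hydrogencarbonate only the carboxylic acid is deprotonated, so the carboxylate should alkylate the primary allylic chloride by SN2 displacement (iodide catalysis) while the phenol stays free and the (E)-alkene of the acid is carried through unchanged.

**Compound list**

1 | hept-6-yn-2-one | CC(=O)CCCC#C | starting material
2 | triethyl phosphonoacetate | CCOC(=O)CP(=O)(OCC)OCC | starting material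
3 | ethyl (2E)-3-methyloct-2-en-7-ynoate | CCOC(=O)/C=C(C)/CCCC#C | intermediate
4 | but-3-en-2-one | C=CC(C)=O | starting material
5 | alkenylcopper, ethyl (2E,7Z)-8-cuprio-3-methyl-7-[(trimethylsilyl)methyl]octa-2,7-dienoate (not isolated) | CCOC(=O)/C=C(C)/CCC/C(C[Si](C)(C)C)=C/[Cu] | intermediate
6 | silyl enol ether, ethyl (2E,7Z)-3-methyl-11-(trimethylsilyloxy)-7-[(trimethylsilyl)methyl]dodeca-2,7,10-trienoate (not isolated) | CCOC(=O)/C=C(C)/CCC/C(C[Si](C)(C)C)=C/CC=C(C)O[Si](C)(C)C | intermediate
7 | ethyl (2E,7Z)-3-methyl-11-oxo-7-[(trimethylsilyl)methyl]dodeca-2,7-dienoate | CCOC(=O)/C=C(C)/CCC/C(C[Si](C)(C)C)=C/CCC(C)=O | intermediate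
8 | (2E,7Z)-3-methyl-7-[(trimethylsilyl)methyl]dodeca-2,7-diene-1,11-diol (racemic at C11) | OC/C=C(C)/CCC/C(C[Si](C)(C)C)=C/CCC(C)O | intermediate
9 | (2E,7Z)-3-methyl-11-oxo-7-[(trimethylsilyl)methyl]dodeca-2,7-dienal | O=C/C=C(C)/CCC/C(C[Si](C)(C)C)=C/CCC(C)=O | intermediate
10 | monocyclic aldehyde, 2-[(1R,2S)-1-methyl-3-methylidene-2-(3-oxobutyl)cyclohexyl]acetaldehyde (not isolated) | O=CC[C@@]1(C)CCCC(=C)[C@@H]1CCC(C)=O | intermediate
11 | aldol adduct, 1-[(4aR,8aS)-3-hydroxy-4a-methyl-8-methylidenedecahydronaphthalen-2-yl]ethan-1-one, C2/C3 diastereomers (not isolated) | CC(=O)C1C(O)C[C@@]2(C)CCCC(=C)[C@@H]2C1 | intermediate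
12 | 1-[(4aR,8aS)-4a-methyl-8-methylidene-1,4,4a,5,6,7,8,8a-octahydronaphthalen-2-yl]ethan-1-one (12-noreudesma-4(15),7-dien-11-one; H-5α, CH3-10β) | CC(=O)C1=CC[C@@]2(C)CCCC(=C)[C@@H]2C1 | intermediate
13 | 1-[(2R,4aR,8aS)-4a-methyl-8-methylidenedecahydronaphthalen-2-yl]ethan-1-one (acetyl equatorial, 7β) | CC(=O)[C@@H]1CC[C@@]2(C)CCCC(=C)[C@@H]2C1 | intermediate
14 | potassium enolate of 13, terminal (not isolated) | [K+].[O-]C(=C)[C@@H]1CC[C@@]2(C)CCCC(=C)[C@@H]2C1 | intermediate
15 | 1-[(2R,4aR,8aS)-4a-methyl-8-methylidenedecahydronaphthalen-2-yl]ethenyl trifluoromethanesulfonate | C=C(OS(=O)(=O)C(F)(F)F)[C@@H]1CC[C@@]2(C)CCCC(=C)[C@@H]2C1 | intermediate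
16 | methyl 2-[(2R,4aR,8aS)-4a-methyl-8-methylidenedecahydronaphthalen-2-yl]prop-2-enoate (methyl costate) | C=C(C(=O)OC)[C@@H]1CC[C@@]2(C)CCCC(=C)[C@@H]2C1 | intermediate
17 | methyl 3ξ-hydroxyeudesma-4(15),11(13)-dien-12-oate (both C3 epimers; H-5α, H-7α, CH3-10β) | C=C(C(=O)OC)[C@@H]1CC[C@@]2(C)CCC(O)C(=C)[C@@H]2C1 | intermediate
18 | chlorosulfite of 17 (not isolated) | C=C(C(=O)OC)[C@@H]1CC[C@@]2(C)CCC(OS(=O)Cl)C(=C)[C@@H]2C1 | intermediate
19 | methyl 15-chloroeudesma-3,11(13)-dien-12-oate, methyl 2-[(2R,4aR,8aR)-8-(chloromethyl)-4a-methyl-1,2,3,4,4a,5,6,8a-octahydronaphthalen-2-yl]prop-2-enoate | C=C(C(=O)OC)[C@@H]1CC[C@@]2(C)CCC=C(CCl)[C@@H]2C1 | intermediate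
20 | (E)-4-hydroxycinnamic acid (p-coumaric acid) | O=C(O)/C=C/c1ccc(O)cc1 | starting material
21 | methyl 2-[(2R,4aR,8aR)-8-({[(2E)-3-(4-hydroxyphenyl)prop-2-enoyl]oxy}methyl)-4a-methyl-1,2,3,4,4a,5,6,8a-octahydronaphthalen-2-yl]prop-2-enoate | C=C(C(=O)OC)[C@@H]1CC[C@@]2(C)CCC=C(COC(=O)/C=C/c3ccc(O)cc3)[C@@H]2C1 | target

**Step count and risks**

Total: 11 steps. Longest linear sequence: 11 steps, from 1 to 21.

Step 5 (the proposed new method, therefore first). The hindered β,β-disubstituted enal may form the iminium ion too slowly, so that acid-promoted protodesilylation of the allylsilane takes over. Facial discrimination at C10 may be poor. The second stage may stall at aldehyde 10 or be diverted by an ene-type closure of the new exocyclic alkene onto C8. Fallback from 9, by known reactions: EtAlCl2 in CH2Cl2 at −78 °C should effect the Lewis-acid-mediated intramolecular Hosomi–Sakurai conjugate allylation and, after a cold aqueous NaHCO3 quench, give the racemic monocyclic aldehyde F1. Piperidine/AcOH in benzene at 60 °C should then close ring B by aldol condensation to the racemic dienone F2. Preparative chromatography on a cellulose tris(3,5-dimethylphenylcarbamate) phase should separate the enantiomers and bring the route back at 12.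

Step 2. Carbometalation of the unactivated alkyne by the stabilized (silylmethyl)copper may be sluggish or lose regiocontrol, and butenone may polymerize before the alkenylcopper adds. Fallback from 3: copper-catalysed borylative alkylation (bis(pinacolato)diboron, ICH2SiMe3, CuCl, 4,5-bis(diphenylphosphino)-9,9-dimethylxanthene, NaOt-Bu, THF) should add boron to the terminal and CH2SiMe3 to the internal alkyne carbon in a syn sense and give alkenylboronate F3. Rhodium-catalysed conjugate addition of F3 to butenone 4 ([RhCl(C8H12)]2, K3PO4, dioxane/H2O, 40 °C) should bring the route back at 7 with the same alkene geometry.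

Step 9. The selenium ene step may not discriminate enough between H-3 and the tertiary H-5 (hydroxylation at C5), and may over-oxidize the alcohol to the enone. Fallback from 16: mCPBA (NaHCO3, CH2Cl2, 0 °C) should epoxidize only the electron-rich exocyclic alkene and give epoxide F4. The hindered base Et2Al(2,2,6,6-tetramethylpiperidide) (toluene, 0 °C) should open it by removing the less hindered H-3 and give the primary allylic alcohol F5. MsCl/Et3N should give mesylate F6, and LiCl in DMF should displace it and bring the route back at 19.

**Further compounds**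

F1 | step 5 | racemic monocyclic aldehyde (racemate of 10) | O=CC[C@@]1(C)CCCC(=C)[C@@H]1CCC(C)=O.O=CC[C@]1(C)CCCC(=C)[C@H]1CCC(C)=O
F2 | step 5 | racemic dienone (racemate of 12) | CC(=O)C1=CC[C@@]2(C)CCCC(=C)[C@@H]2C1.CC(=O)C1=CC[C@]2(C)CCCC(=C)[C@H]2C1
F3 | step 2 | ethyl (2E,7Z)-3-methyl-8-(4,4,5,5-tetramethyl-1,3,2-dioxaborolan-2-yl)-7-[(trimethylsilyl)methyl]octa-2,7-dienoate | CCOC(=O)/C=C(C)/CCC/C(C[Si](C)(C)C)=C/B1OC(C)(C)C(C)(C)O1
F4 | step 9 | methyl 4,15-epoxyeudesm-11(13)-en-12-oate (C4 epimers) | C=C(C(=O)OC)[C@@H]1CC[C@@]2(C)CCCC3(CO3)[C@@H]2C1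
F5 | step 9 | methyl 15-hydroxyeudesma-3,11(13)-dien-12-oate | C=C(C(=O)OC)[C@@H]1CC[C@@]2(C)CCC=C(CO)[C@@H]2C1
F6 | step 9 | methyl 15-(methanesulfonyloxy)eudesma-3,11(13)-dien-12-oate | C=C(C(=O)OC)[C@@H]1CC[C@@]2(C)CCC=C(COS(C)(=O)=O)[C@@H]2C1
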